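The upper flavan's pyran ring (ring C) is cut at C3–C4 and O1–C8a, leaving a three-atom O1–C2–C3 unit that is an aryl oxirane. The key step is an anionic [3+3] annulation: the doubly benzylic C4 carbanion, flanked by ring A and the phloroglucinol ring of the epiafzelechin unit, opens (R)-4-benzyloxystyrene oxide at CH2, and the released C2 alkoxide displaces the fluorine on C8a of ring A; base equilibration at C4 then delivers the 2,4-cis chroman. The precursor is a benzylated 8-bromo-6-(2-fluorobenzyl)epiafzelechin, made by Friedel–Crafts benzylation of the natural flavan-3-ol with C8 blocked. Hydrogenolysis finishes the synthesis.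

Key step: step 6

Assumption: (−)-epiafzelechin (1) is bought as the isolated natural product; its (2R,3R) centers are carried through unchanged.

Step 1
Reactants: 1 (−)-epiafzelechin, (2R,3R)-2-(4-hydroxyphenyl)chromane-3,5,7-triol
Product: 2 (2R,3R)-3,5,7-tris(benzyloxy)-2-[4-(benzyloxy)phenyl]chromane
Conditions: NaH (4.5 equiv), BnBr (4.5 equiv), DMF, −20 °C → rt
Reagents that add atoms: benzyl bromide, BrCc1ccccc1
Why: Williamson etherification in which the three phenols and the C3 hydroxyl are benzylated as their oxyanions form, the low temperature and the bromide present from the start leaving no time for base-induced opening of the pyran ring, so that C2 and C3 stay (R,R).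

Step 2
Reactants: 2 (2R,3R)-3,5,7-tris(benzyloxy)-2-[4-(benzyloxy)phenyl]chromane
Product: 3 (2R,3R)-3,5,7-tris(benzyloxy)-2-[4-(benzyloxy)phenyl]-8-bromochromane
Conditions: NBS (1.05 equiv), CH2Cl2, −78 °C → rt
Reagents that add atoms: N-bromosuccinimide, O=C1CCC(=O)N1Br
Why: Electrophilic aromatic bromination, which should go to C8 because this position, flanked by O1 and the 7-benzyloxy group, is the most nucleophilic one of a 5,7-dialkoxyflavan, so that bromine blocks C8 for the next ring substitution.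

Step 3
Reactants: 4 4-(benzyloxy)-2-fluorobenzaldehyde
Product: 5 [4-(benzyloxy)-2-fluorophenyl]methanol
Conditions: NaBH4, MeOH/THF, 0 °C
Reagents that add atoms: none
Why: Borohydride reduction of an aryl aldehyde to the benzylic alcohol, which the aryl fluoride and the benzyl ether tolerate.

Step 4
Reactants: 3 (2R,3R)-3,5,7-tris(benzyloxy)-2-[4-(benzyloxy)phenyl]-8-bromochromane; 5 [4-(benzyloxy)-2-fluorophenyl]methanol
Product: 6 (2R,3R)-3,5,7-tris(benzyloxy)-6-[4-(benzyloxy)-2-fluorobenzyl]-2-[4-(benzyloxy)phenyl]-8-bromochromane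
Conditions: BF3·OEt2 (0.3 equiv), 4 Å molecular sieves, CH2Cl2, −40 → 0 °C, slow addition of 5
Reagents that add atoms: none
Why: Friedel–Crafts benzylation in which BF3·OEt2 ionises the para-alkoxybenzylic alcohol 5 to a stabilised benzylic cation that is captured by C6, the only free position of the phloroglucinol-type ring of 3 because C8 carries bromine, without forming or touching a stereocenter.

Step 5
Reactants: 7 1-[4-(benzyloxy)phenyl]-2-bromoethan-1-one
Product: 9 (R)-2-[4-(benzyloxy)phenyl]oxirane, via bromohydrin 8 (not isolated)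
Conditions: (R)-Me-CBS oxazaborolidine (C18H20BNO, 10 mol%), BH3·SMe2 (0.7 equiv), THF, 0 °C; then 2 M NaOH, rt; purification on Et3N-deactivated silica
Reagents that add atoms: none
Why: Corey–Bakshi–Shibata reduction followed by Williamson-type ring closure, in which the (R)-oxazaborolidine (the enantiomer that turns acetophenone into (S)-1-phenylethanol) treats the aryl group as the large substituent and delivers hydride to give (R)-bromohydrin 8, whose alkoxide displaces bromide at CH2 so that the stereocenter passes unchanged into (R)-9.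

Step 6
Reactants: 6 (2R,3R)-3,5,7-tris(benzyloxy)-6-[4-(benzyloxy)-2-fluorobenzyl]-2-[4-(benzyloxy)phenyl]-8-bromochromane; 9 (R)-2-[4-(benzyloxy)phenyl]oxirane
Product: 12 (2R,3R)-3,5,7-tris(benzyloxy)-6-[(2S,4S)-7-(benzyloxy)-2-(4-(benzyloxy)phenyl)chroman-4-yl]-2-[4-(benzyloxy)phenyl]-8-bromochromane, via ring-opened lithium alkoxide 10 (not isolated), via 2,4-trans chroman 11 (not isolated)
Conditions: LiN(iPr)2 (1.05 equiv), THF, −78 °C, 2 h; 9 (1.2 equiv), −78 → 0 °C; then KOtBu (0.5 equiv), 18-crown-6, DMSO, 70 °C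
Reagents that add atoms: none
Why: LiN(iPr)2 deprotonates the doubly benzylic C4–H2 of 6 (held at −78 °C so that any ring lithiation next to fluorine funnels back to the more stable diarylmethyl anion before LiF can be lost), the carbanion opens epoxide 9 by SN2 attack at the unhindered CH2 (C3–C4), and after the switch to KOtBu/DMSO the C2 alkoxide closes the pyran ring by intramolecular SNAr at the C8a–F carbon (O1–C8a). The closest known reaction types are the alkylation of diarylmethyl anions with epoxides and the intramolecular alkoxide SNAr of ortho-fluoroaryl alcohols to chromans, run here in one pot. The ring closes in a 6-exo-trig addition–elimination through a Meisenheimer intermediate. C2 is the untouched stereocenter of 9 (no bond to it is broken, so (R)-9 maps onto 2S), while C4 is formed without bias and is then set by reversible deprotonation of the diaryl C4–H in KOtBu/DMSO, which should funnel the trans chroman 11 into the 2,4-cis isomer 12 that carries both aryl groups pseudo-equatorial on the half-chair. The step needs terminal regioselectivity in the epoxide opening, secured by the bulky delocalised carbanion and the absence of a strong Lewis acid, and benzylic over aryl metalation, secured by the higher acidity of the diarylmethane and by the fully substituted lower ring.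

Step 7
Reactants: 12 (2R,3R)-3,5,7-tris(benzyloxy)-6-[(2S,4S)-7-(benzyloxy)-2-(4-(benzyloxy)phenyl)chroman-4-yl]-2-[4-(benzyloxy)phenyl]-8-bromochromane
Product: 13 (2R,3R)-6-[(2S,4S)-7-hydroxy-2-(4-hydroxyphenyl)chroman-4-yl]-2-(4-hydroxyphenyl)chromane-3,5,7-triol (CNP0167324.1)
Conditions: H2 (1 atm), Pd(OH)2/C, Et3N (2 equiv), THF/MeOH/H2O, rt
Reagents that add atoms: none
Why: Catalytic hydrogenolysis should cleave the six benzyl ethers and the aryl C–Br bond in one operation while Et3N traps HBr and so protects the acid-labile C4–C6 bond, no stereocenter being touched.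

Compound list
1 | (−)-epiafzelechin, (2R,3R)-2-(4-hydroxyphenyl)chromane-3,5,7-triol | Oc1cc(O)c2C[C@@H](O)[C@@H](c3ccc(O)cc3)Oc2c1 | starting material
2 | (2R,3R)-3,5,7-tris(benzyloxy)-2-[4-(benzyloxy)phenyl]chromane | c1ccccc1COc1cc(OCc2ccccc2)c2C[C@@H](OCc3ccccc3)[C@@H](c3ccc(OCc4ccccc4)cc3)Oc2c1 | intermediate
3 | (2R,3R)-3,5,7-tris(benzyloxy)-2-[4-(benzyloxy)phenyl]-8-bromochromane | c1ccccc1COc1cc(OCc2ccccc2)c2C[C@@H](OCc3ccccc3)[C@@H](c3ccc(OCc4ccccc4)cc3)Oc2c1Br | intermediate
4 | 4-(benzyloxy)-2-fluorobenzaldehyde | O=Cc1ccc(OCc2ccccc2)cc1F | starting material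
5 | [4-(benzyloxy)-2-fluorophenyl]methanol | OCc1ccc(OCc2ccccc2)cc1F | intermediate
6 | (2R,3R)-3,5,7-tris(benzyloxy)-6-[4-(benzyloxy)-2-fluorobenzyl]-2-[4-(benzyloxy)phenyl]-8-bromochromane | c1ccccc1COc1c(Cc2ccc(OCc3ccccc3)cc2F)c(OCc2ccccc2)c2C[C@@H](OCc3ccccc3)[C@@H](c3ccc(OCc4ccccc4)cc3)Oc2c1Br | intermediate
7 | 1-[4-(benzyloxy)phenyl]-2-bromoethan-1-one | O=C(CBr)c1ccc(OCc2ccccc2)cc1 | starting material
8 | (R)-1-[4-(benzyloxy)phenyl]-2-bromoethan-1-ol | O[C@@H](CBr)c1ccc(OCc2ccccc2)cc1 | intermediate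
9 | (R)-2-[4-(benzyloxy)phenyl]oxirane | c1ccccc1COc1ccc([C@@H]2CO2)cc1 | intermediate
10 | lithium (1S)-1-[4-(benzyloxy)phenyl]-3-[4-(benzyloxy)-2-fluorophenyl]-3-[(2R,3R)-3,5,7-tris(benzyloxy)-2-(4-(benzyloxy)phenyl)-8-bromochroman-6-yl]propan-1-olate, both epimers at C3 of the chain (the future C4) | c1ccccc1COc1ccc([C@@H]([O-])CC(c2c(OCc3ccccc3)c(Br)c3c(c2OCc2ccccc2)C[C@@H](OCc2ccccc2)[C@@H](c2ccc(OCc4ccccc4)cc2)O3)c2ccc(OCc3ccccc3)cc2F)cc1.[Li+] | intermediate
11 | (2R,3R)-3,5,7-tris(benzyloxy)-6-[(2S,4R)-7-(benzyloxy)-2-(4-(benzyloxy)phenyl)chroman-4-yl]-2-[4-(benzyloxy)phenyl]-8-bromochromane (2,4-trans epimer of 12) | c1ccccc1COc1ccc([C@@H]2C[C@@H](c3c(OCc5ccccc5)c(Br)c4c(c3OCc3ccccc3)C[C@@H](OCc3ccccc3)[C@@H](c3ccc(OCc5ccccc5)cc3)O4)c3ccc(OCc4ccccc4)cc3O2)cc1 | intermediate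
12 | (2R,3R)-3,5,7-tris(benzyloxy)-6-[(2S,4S)-7-(benzyloxy)-2-(4-(benzyloxy)phenyl)chroman-4-yl]-2-[4-(benzyloxy)phenyl]-8-bromochromane | c1ccccc1COc1ccc([C@@H]2C[C@H](c3c(OCc5ccccc5)c(Br)c4c(c3OCc3ccccc3)C[C@@H](OCc3ccccc3)[C@@H](c3ccc(OCc5ccccc5)cc3)O4)c3ccc(OCc4ccccc4)cc3O2)cc1 | intermediate
13 | (2R,3R)-6-[(2S,4S)-7-hydroxy-2-(4-hydroxyphenyl)chroman-4-yl]-2-(4-hydroxyphenyl)chromane-3,5,7-triol | Oc1ccc([C@@H]2C[C@H](c3c(O)cc4c(c3O)C[C@@H](O)[C@@H](c3ccc(O)cc3)O4)c3ccc(O)cc3O2)cc1 | target

Total step count: 7. Longest linear sequence: 5 steps (steps 1, 2, 4, 6, 7).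

Steps most likely to fail

Step 6. Three processes can spoil it. The exchange of the diaryl C4–H may be too slow, so that the facial non-selectivity of the carbanion alkylation is not corrected and cis and trans chromans both remain. Ring metalation next to fluorine may be followed by loss of LiF. The benzyl ethers may erode in hot KOtBu/DMSO. The fallback decouples bond formation from stereocontrol. It sets out from 6 and 9, which are united with LiN(iPr)2 in THF (−78 → 0 °C) and quenched cold with NH4Cl. This should give the two acyclic alcohols epimeric at the diaryl carbon, (1S,3R)-1-[4-(benzyloxy)phenyl]-3-[4-(benzyloxy)-2-fluorophenyl]-3-[(2R,3R)-3,5,7-tris(benzyloxy)-2-(4-(benzyloxy)phenyl)-8-bromochroman-6-yl]propan-1-ol F1 and its (1S,3S)-epimer F2. These diastereomers are separated by chromatography and F2 is set aside. F1 is closed with NaH in DMF at 80 °C, where the diaryl C–H does not exchange, and the route is rejoined at 12.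

Step 4. The benzylic cation of 5 may oligomerise, or be transferred reversibly between oxygen and carbon, faster than it is captured at the doubly flanked C6. The fallback brings the carbon in at the acyl level and sets out from 3. Compound 3 is acylated at C6 with purchased 4-(benzyloxy)-2-fluorobenzoic acid activated by (CF3CO)2O in CH2Cl2 (Friedel–Crafts acylation through the mixed anhydride, which cannot self-condense). This should give the diaryl ketone [4-(benzyloxy)-2-fluorophenyl][(2R,3R)-3,5,7-tris(benzyloxy)-2-(4-(benzyloxy)phenyl)-8-bromochroman-6-yl]methanone F3. F3 is deoxygenated with Et3SiH and BF3·OEt2 in CH2Cl2/MeCN (ionic hydrogenation), and the route is rejoined at 6.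

Step 7. Bromide may inhibit the catalyst so that hydrogenolysis of the hindered benzyl ethers stalls, or HBr may fragment the acid-labile C4–C6 bond before deprotection is complete. The fallback removes bromine first without hydrogen and sets out from 12. Compound 12 is treated with n-BuLi in THF at −78 °C (bromine–lithium exchange) and quenched with MeOH. This should give the bromine-free hexabenzyl ether (2R,3R)-3,5,7-tris(benzyloxy)-6-[(2S,4S)-7-(benzyloxy)-2-(4-(benzyloxy)phenyl)chroman-4-yl]-2-[4-(benzyloxy)phenyl]chromane F4. F4 is debenzylated with H2 and Pd(OH)2/C in THF/MeOH, and the route is rejoined at 13.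

Further compounds
F1 | step 6 | (1S,3R)-1-[4-(benzyloxy)phenyl]-3-[4-(benzyloxy)-2-fluorophenyl]-3-[(2R,3R)-3,5,7-tris(benzyloxy)-2-(4-(benzyloxy)phenyl)-8-bromochroman-6-yl]propan-1-ol | c1ccccc1COc1ccc([C@@H](O)C[C@H](c2c(OCc3ccccc3)c(Br)c3c(c2OCc2ccccc2)C[C@@H](OCc2ccccc2)[C@@H](c2ccc(OCc4ccccc4)cc2)O3)c2ccc(OCc3ccccc3)cc2F)cc1
F2 | step 6 | (1S,3S)-1-[4-(benzyloxy)phenyl]-3-[4-(benzyloxy)-2-fluorophenyl]-3-[(2R,3R)-3,5,7-tris(benzyloxy)-2-(4-(benzyloxy)phenyl)-8-bromochroman-6-yl]propan-1-ol | c1ccccc1COc1ccc([C@@H](O)C[C@@H](c2c(OCc3ccccc3)c(Br)c3c(c2OCc2ccccc2)C[C@@H](OCc2ccccc2)[C@@H](c2ccc(OCc4ccccc4)cc2)O3)c2ccc(OCc3ccccc3)cc2F)cc1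
F3 | step 4 | [4-(benzyloxy)-2-fluorophenyl][(2R,3R)-3,5,7-tris(benzyloxy)-2-(4-(benzyloxy)phenyl)-8-bromochroman-6-yl]methanone | c1ccccc1COc1c(C(=O)c2ccc(OCc3ccccc3)cc2F)c(OCc2ccccc2)c2C[C@@H](OCc3ccccc3)[C@@H](c3ccc(OCc4ccccc4)cc3)Oc2c1Br
F4 | step 7 | (2R,3R)-3,5,7-tris(benzyloxy)-6-[(2S,4S)-7-(benzyloxy)-2-(4-(benzyloxy)phenyl)chroman-4-yl]-2-[4-(benzyloxy)phenyl]chromane | c1ccccc1COc1ccc([C@@H]2C[C@H](c3c(OCc5ccccc5)cc4c(c3OCc3ccccc3)C[C@@H](OCc3ccccc3)[C@@H](c3ccc(OCc5ccccc5)cc3)O4)c3ccc(OCc4ccccc4)cc3O2)cc1
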